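**Plan**
- Cuts: the three late O–C bonds of the protecting groups (two peri O–CH3, one O–benzyl). In unit 2 (the flavone carrying the ether at C6): O1–C2, C2–C3 and C4–C4a. In unit 1 (the flavone whose ring B carries the ether oxygen): C3–C4 and O1–C2. Finally the aryl–O bond at C4' of unit 1.
- Enabling feature: in unit 1 the carbonyl carbon C4 sits on C4a of ring A, next to the oxygen-bearing C8a. It is therefore the formyl carbon of a salicylaldehyde (2-hydroxy-4,6-dimethoxybenzaldehyde), and C3 and C2 map onto the ylide carbon and the ketone carbon of an aroyl sulfoxonium ylide that already holds the diaryl ether.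
- Forward order: diaryl ether by SNAr, phenol by Baeyer–Villiger, benzyl ether, acid, ylide; ring C of unit 1 by formyl C–H annulation; then debenzylation, acetylation, chalcone, ring C of unit 2; BCl3 last.
- Stereochemistry: the target has no stereocentre. The only stereo-element on the way, the E double bond of the chalcone, disappears on cyclization.

Key step: step 6

Remark on the chemistry: the target is achiral. 4-Fluorobenzonitrile is used as the SNAr acceptor instead of a 4-fluorobenzoate, because the hindered, formyl-deactivated phenoxide of syringaldehyde needs the stronger activation; this costs one hydrolysis step.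

**Step 1**
Reactants: 1 syringaldehyde (4-hydroxy-3,5-dimethoxybenzaldehyde); 2 4-fluorobenzonitrile
Product: 3 4-(4-formyl-2,6-dimethoxyphenoxy)benzonitrile
Conditions: K2CO3 (2 equiv), DMSO, 120 °C
Reagents that add atoms: none
Why: Nucleophilic aromatic substitution (SNAr) should work because the para-cyano group stabilizes the Meisenheimer adduct, fluoride is the best leaving group, and the aldehyde cannot enolize.

**Step 2**
Reactants: 3 4-(4-formyl-2,6-dimethoxyphenoxy)benzonitrile
Product: 5 4-(4-hydroxy-2,6-dimethoxyphenoxy)benzonitrile, via aryl formate 4 (not isolated)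
Conditions: mCPBA (1.5 equiv), CH2Cl2, rt; then K2CO3 (cat.), MeOH, rt
Reagents that add atoms: 3-chloroperoxybenzoic acid (mCPBA), O=C(OO)c1cccc(Cl)c1
Why: Baeyer–Villiger (Dakin-type) oxidation should favour aryl migration because of the para aryloxy donor, as with 3,4,5-trialkoxybenzaldehydes; the formate is then cleaved by transesterification, and the nitrile is inert to the peracid.

**Step 3**
Reactants: 5 4-(4-hydroxy-2,6-dimethoxyphenoxy)benzonitrile
Product: 6 4-[4-(benzyloxy)-2,6-dimethoxyphenoxy]benzonitrile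
Conditions: BnBr (1.2 equiv), K2CO3 (2 equiv), DMF, 50 °C
Reagents that add atoms: benzyl bromide, BrCc1ccccc1
Why: Williamson ether synthesis on an unhindered phenoxide is reliable and masks the phenol through the ylide and rhodium steps.

**Step 4**
Reactants: 6 4-[4-(benzyloxy)-2,6-dimethoxyphenoxy]benzonitrile
Product: 7 4-[4-(benzyloxy)-2,6-dimethoxyphenoxy]benzoic acid
Conditions: KOH (excess), EtOH/H2O, reflux; then aq. HCl
Reagents that add atoms: potassium hydroxide, [K+].[OH-]; water, O
Why: Alkaline nitrile hydrolysis of a 4-aryloxybenzonitrile is standard, and the benzyl, methyl and diaryl ethers are stable to hot hydroxide.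

**Step 5**
Reactants: 7 4-[4-(benzyloxy)-2,6-dimethoxyphenoxy]benzoic acid
Product: 9 dimethylsulfoxonium 2-{4-[4-(benzyloxy)-2,6-dimethoxyphenoxy]phenyl}-2-oxoethylide, via acid chloride 8 (not isolated)
Conditions: (COCl)2 (1.5 equiv), DMF (cat.), CH2Cl2, 0 °C to rt, evaporate; then Me3S(O)I (3 equiv), KOtBu (3 equiv), THF, reflux 2 h, 8 added at 0 °C to rt
Reagents that add atoms: trimethylsulfoxonium iodide, C[S+](C)(C)=O.[I-]; oxalyl chloride, O=C(Cl)C(=O)Cl (chlorine of 8 only)
Why: Acylation of dimethylsulfoxonium methylide (the Corey–Chaykovsky reagent) by an aroyl chloride is the usual route to aroyl sulfoxonium ylides, a second equivalent of the methylide removing the proton of the acylated salt.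

**Step 6**
Reactants: 10 2-hydroxy-4,6-dimethoxybenzaldehyde; 9 dimethylsulfoxonium 2-{4-[4-(benzyloxy)-2,6-dimethoxyphenoxy]phenyl}-2-oxoethylide
Product: 12 2-{4-[4-(benzyloxy)-2,6-dimethoxyphenoxy]phenyl}-5,7-dimethoxy-4H-chromen-4-one, via 1,3-diketone 11 (not isolated)
Conditions: [Cp*RhCl2]2 (4 mol%), AgSbF6 (16 mol%), NaOAc (30 mol%), PivOH (1 equiv), DCE, 100 °C, N2
Reagents that add atoms: none
Why: AgSbF6 strips chloride from [Cp*RhCl2]2 to give a cationic Cp*Rh species (trivalent rhodium) that binds the phenoxide of 10 and cleaves the adjacent formyl C–H by acetate-assisted metalation, giving a five-membered acyl rhodacycle. Ylide 9 then coordinates through carbon, expels dimethyl sulfoxide to form a rhodium carbene, and 1,1-migratory insertion of the acyl group into the carbene makes the C3–C4 bond; protonolysis by pivalic acid releases diketone 11 and returns the catalyst. The closest known reaction type is the Cp*Rh-catalysed annulation of salicylaldehydes with aroyl sulfoxonium ylides to flavones, here applied to a 6-methoxy salicylaldehyde and a larger ylide. The ring closes by 6-exo-trig addition of the phenol oxygen to the aryl ketone of 11 (O1–C2), followed by acid-promoted loss of water to the aromatic pyranone. No stereocentre is formed. The step needs only chemoselectivity (acyl–rhodium insertion rather than O–H insertion or metalation of the ylide's own ortho C–H bonds), and the phenoxide ortho to the formyl group secures it by chelation, while the benzyl ether, methyl ethers and diaryl ether stay inert.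

**Step 7**
Reactants: 12 2-{4-[4-(benzyloxy)-2,6-dimethoxyphenoxy]phenyl}-5,7-dimethoxy-4H-chromen-4-one
Product: 13 2-[4-(4-hydroxy-2,6-dimethoxyphenoxy)phenyl]-5,7-dimethoxy-4H-chromen-4-one
Conditions: H2 (1 atm), 10% Pd/C, THF/MeOH, rt
Reagents that add atoms: none
Why: Catalytic hydrogenolysis cleaves the benzyl aryl ether under conditions that routinely leave the C2–C3 double bond of flavones untouched.

**Step 8**
Reactants: 13 2-[4-(4-hydroxy-2,6-dimethoxyphenoxy)phenyl]-5,7-dimethoxy-4H-chromen-4-one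
Product: 14 2-[4-(3-acetyl-4-hydroxy-2,6-dimethoxyphenoxy)phenyl]-5,7-dimethoxy-4H-chromen-4-one
Conditions: Ac2O (2 equiv), BF3·OEt2, 70 °C; work-up aq. NaOAc, MeOH, 60 °C
Reagents that add atoms: acetic anhydride, CC(=O)OC(C)=O
Why: BF3-mediated Friedel–Crafts (Fries-type) ortho-acylation of a phloroglucinol-type phenol should hit one of the two equivalent positions next to the free OH (para is blocked by the ether), while the BF3-complexed flavone ring A is deactivated.

**Step 9**
Reactants: 14 2-[4-(3-acetyl-4-hydroxy-2,6-dimethoxyphenoxy)phenyl]-5,7-dimethoxy-4H-chromen-4-one; 15 4-(benzyloxy)benzaldehyde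
Product: 16 2-{4-[3-{(2E)-3-[4-(benzyloxy)phenyl]prop-2-enoyl}-4-hydroxy-2,6-dimethoxyphenoxy]phenyl}-5,7-dimethoxy-4H-chromen-4-one
Conditions: 15 (1.3 equiv), KOH (50% aq.), EtOH/THF, rt
Reagents that add atoms: none
Why: Claisen–Schmidt condensation of a 2'-hydroxyacetophenone with a non-enolizable aryl aldehyde should give the chalcone, the E geometry arising from E1cB elimination to the conjugated, thermodynamically preferred alkene.

**Step 10**
Reactants: 16 the (E)-2'-hydroxychalcone of step 9
Product: 17 2-[4-(benzyloxy)phenyl]-6-[4-(5,7-dimethoxy-4-oxo-4H-chromen-2-yl)phenoxy]-5,7-dimethoxy-4H-chromen-4-one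
Conditions: I2 (10 mol%), DMSO, 130 °C; work-up aq. Na2S2O3
Reagents that add atoms: none
Why: Iodine-catalysed oxidative cyclization of 2'-hydroxychalcones in DMSO (6-endo oxa-Michael closure and dehydrogenation, DMSO as terminal oxidant) is the standard flavone synthesis, and catalytic iodine limits ring iodination.

**Step 11**
Reactants: 17 2-[4-(benzyloxy)phenyl]-6-[4-(5,7-dimethoxy-4-oxo-4H-chromen-2-yl)phenoxy]-5,7-dimethoxy-4H-chromen-4-one
Product: 18 5-hydroxy-6-[4-(5-hydroxy-7-methoxy-4-oxo-4H-chromen-2-yl)phenoxy]-2-(4-hydroxyphenyl)-7-methoxy-4H-chromen-4-one (target)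
Conditions: BCl3 (8 equiv, 1 M in CH2Cl2), C6HMe5 (3 equiv), CH2Cl2, −78 °C to rt; MeOH, then aq. HCl
Reagents that add atoms: none
Why: Chelation-controlled Lewis-acid ether cleavage: BCl3 bound to each C4 carbonyl should remove only the peri 5-methoxy groups and, with pentamethylbenzene as cation trap, the benzyl ether, leaving both 7-methoxy groups and the diaryl ether intact.

**Compound list**
1 | syringaldehyde | COc1cc(C=O)cc(OC)c1O | starting material
2 | 4-fluorobenzonitrile | N#Cc1ccc(F)cc1 | starting material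
3 | 4-(4-formyl-2,6-dimethoxyphenoxy)benzonitrile | COc1cc(C=O)cc(OC)c1Oc1ccc(C#N)cc1 | intermediate
4 | 4-(4-cyanophenoxy)-3,5-dimethoxyphenyl formate | COc1cc(OC=O)cc(OC)c1Oc1ccc(C#N)cc1 | intermediate (not isolated)
5 | 4-(4-hydroxy-2,6-dimethoxyphenoxy)benzonitrile | COc1cc(O)cc(OC)c1Oc1ccc(C#N)cc1 | intermediate
6 | 4-[4-(benzyloxy)-2,6-dimethoxyphenoxy]benzonitrile | COc1cc(OCc2ccccc2)cc(OC)c1Oc1ccc(C#N)cc1 | intermediate
7 | 4-[4-(benzyloxy)-2,6-dimethoxyphenoxy]benzoic acid | COc1cc(OCc2ccccc2)cc(OC)c1Oc1ccc(C(=O)O)cc1 | intermediate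
8 | 4-[4-(benzyloxy)-2,6-dimethoxyphenoxy]benzoyl chloride | COc1cc(OCc2ccccc2)cc(OC)c1Oc1ccc(C(=O)Cl)cc1 | intermediate (not isolated)
9 | dimethylsulfoxonium 2-{4-[4-(benzyloxy)-2,6-dimethoxyphenoxy]phenyl}-2-oxoethylide | CS(C)(=O)=CC(=O)c1ccc(Oc2c(OC)cc(OCc3ccccc3)cc2OC)cc1 | intermediate
10 | 2-hydroxy-4,6-dimethoxybenzaldehyde | COc1cc(O)c(C=O)c(OC)c1 | starting material
11 | 1-{4-[4-(benzyloxy)-2,6-dimethoxyphenoxy]phenyl}-3-(2-hydroxy-4,6-dimethoxyphenyl)propane-1,3-dione | COc1cc(O)c(C(=O)CC(=O)c2ccc(Oc3c(OC)cc(OCc4ccccc4)cc3OC)cc2)c(OC)c1 | intermediate (not isolated)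
12 | 2-{4-[4-(benzyloxy)-2,6-dimethoxyphenoxy]phenyl}-5,7-dimethoxy-4H-chromen-4-one | COc1cc(OC)c2c(=O)cc(-c3ccc(Oc4c(OC)cc(OCc5ccccc5)cc4OC)cc3)oc2c1 | intermediate
13 | 2-[4-(4-hydroxy-2,6-dimethoxyphenoxy)phenyl]-5,7-dimethoxy-4H-chromen-4-one | COc1cc(OC)c2c(=O)cc(-c3ccc(Oc4c(OC)cc(O)cc4OC)cc3)oc2c1 | intermediate
14 | 2-[4-(3-acetyl-4-hydroxy-2,6-dimethoxyphenoxy)phenyl]-5,7-dimethoxy-4H-chromen-4-one | COc1cc(OC)c2c(=O)cc(-c3ccc(Oc4c(OC)cc(O)c(C(C)=O)c4OC)cc3)oc2c1 | intermediate
15 | 4-(benzyloxy)benzaldehyde | O=Cc1ccc(OCc2ccccc2)cc1 | starting material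
16 | 2-{4-[3-{(2E)-3-[4-(benzyloxy)phenyl]prop-2-enoyl}-4-hydroxy-2,6-dimethoxyphenoxy]phenyl}-5,7-dimethoxy-4H-chromen-4-one | COc1cc(OC)c2c(=O)cc(-c3ccc(Oc4c(OC)cc(O)c(C(=O)/C=C/c5ccc(OCc6ccccc6)cc5)c4OC)cc3)oc2c1 | intermediate
17 | 2-[4-(benzyloxy)phenyl]-6-[4-(5,7-dimethoxy-4-oxo-4H-chromen-2-yl)phenoxy]-5,7-dimethoxy-4H-chromen-4-one | COc1cc(OC)c2c(=O)cc(-c3ccc(Oc4c(OC)cc5oc(-c6ccc(OCc7ccccc7)cc6)cc(=O)c5c4OC)cc3)oc2c1 | intermediate
18 | 5-hydroxy-6-[4-(5-hydroxy-7-methoxy-4-oxo-4H-chromen-2-yl)phenoxy]-2-(4-hydroxyphenyl)-7-methoxy-4H-chromen-4-one | COc1cc(O)c2c(=O)cc(-c3ccc(Oc4c(OC)cc5oc(-c6ccc(O)cc6)cc(=O)c5c4O)cc3)oc2c1 | target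

**Step count**
Total steps: 11. Longest linear sequence: 11 steps (1 to 18); compounds 2, 10 and 15 enter as purchased building blocks.

**Steps most likely to fail**

Step 6. The formyl C–H metalation may be slow next to the 6-methoxy group. The rhodium carbene may insert into the O–H bond, or the ylide may be consumed through metalation of its own ortho C–H bonds. Cyclodehydration of the diketone may stall. The fallback is a Baker–Venkataraman route that sets out from acid 7 and comes back at 12. Acid 7 is converted to acid chloride 8 as in step 5 and used to O-acylate commercial 2'-hydroxy-4',6'-dimethoxyacetophenone (pyridine, DMAP, CH2Cl2), which should give 2-acetyl-3,5-dimethoxyphenyl 4-[4-(benzyloxy)-2,6-dimethoxyphenoxy]benzoate F1. KOtBu in THF should shift the aroyl group from oxygen to the enolate carbon to give diketone 11, this time isolated. AcOH with catalytic H2SO4 at 90 °C should then close it to 12.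

Step 9. Hydroxide may attack C2 of the existing pyranone and open ring C of unit 1 while the aldol condensation of the doubly ortho-substituted ketone runs slowly. The fallback sets out from 14 and comes back at 17, bypassing 16 and step 10. Compound 14 is deprotonated with LiN(SiMe3)2 (4 equiv, THF, −78 °C) and C-aroylated with 4-(benzyloxy)benzoyl chloride, which should give 1-{3-[4-(5,7-dimethoxy-4-oxo-4H-chromen-2-yl)phenoxy]-6-hydroxy-2,4-dimethoxyphenyl}-3-[4-(benzyloxy)phenyl]propane-1,3-dione F2. TsOH in toluene at reflux should cyclodehydrate it to 17, so that no hydroxide touches unit 1.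

Step 8. Complexation of BF3 by the flavone carbonyl may stall the acylation, and forcing it may cause partial loss of the peri 5-methoxy group or acylation elsewhere. The fallback sets out from 13 and comes back at 17, bypassing 14, 15 and 16, by repeating the annulation of step 6. Phenoxide-directed ortho-formylation of 13 (MgCl2, Et3N, paraformaldehyde, MeCN, reflux) should give 3-[4-(5,7-dimethoxy-4-oxo-4H-chromen-2-yl)phenoxy]-6-hydroxy-2,4-dimethoxybenzaldehyde F3. The ylide dimethylsulfoxonium 2-[4-(benzyloxy)phenyl]-2-oxoethylide F4 is made from 4-(benzyloxy)benzoyl chloride and dimethylsulfoxonium methylide as in step 5. The conditions of step 6 applied to F3 and F4 should then give 17 by way of the 1,3-diketone F2 (not isolated).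

**Further compounds**
F1 | step 6 | 2-acetyl-3,5-dimethoxyphenyl 4-[4-(benzyloxy)-2,6-dimethoxyphenoxy]benzoate | CC(=O)c1c(OC)cc(OC)cc1OC(=O)c1ccc(Oc2c(OC)cc(OCc3ccccc3)cc2OC)cc1
F2 | step 9 | 1-{3-[4-(5,7-dimethoxy-4-oxo-4H-chromen-2-yl)phenoxy]-6-hydroxy-2,4-dimethoxyphenyl}-3-[4-(benzyloxy)phenyl]propane-1,3-dione | COc1cc(OC)c2c(=O)cc(-c3ccc(Oc4c(OC)cc(O)c(C(=O)CC(=O)c5ccc(OCc6ccccc6)cc5)c4OC)cc3)oc2c1
F3 | step 8 | 3-[4-(5,7-dimethoxy-4-oxo-4H-chromen-2-yl)phenoxy]-6-hydroxy-2,4-dimethoxybenzaldehyde | COc1cc(OC)c2c(=O)cc(-c3ccc(Oc4c(OC)cc(O)c(C=O)c4OC)cc3)oc2c1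
F4 | step 8 | dimethylsulfoxonium 2-[4-(benzyloxy)phenyl]-2-oxoethylide | CS(C)(=O)=CC(=O)c1ccc(OCc2ccccc2)cc1
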